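**Plan**
- Cuts: first O1–C2 of ring C (oxa-Michael), giving the open 2',4',6'-trihydroxychalcone. Then C4a–C5 of ring A (the same bond as C4a–C8a in the symmetric chalcone), giving an open 3,5,7-trioxo ester. Then C6–C7 of that chain, giving a triacetate trianion and a cinnamoyl Weinreb amide whose C=C comes from olefination of the ring B aldehyde.
- Enabling feature: ring A (C4a, C5, C6, C7, C8, C8a) carries oxygen on C5, C7 and C8a and the acyl carbon C4 on C4a. It is an acylphloroglucinol, so C5–C6–C7–C8–C8a–C4a are C1–C6 of a chain of alternating carbonyls and C4, C3, C2 are its C7, C8, C9.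
- Forward: ring B aldehyde (4-O-prenyl, 3-O-silyl), then the E-cinnamoyl amide, then the chain joined at C6–C7, then ring A closed and aromatised by Claisen condensation, then the silyl ether removed, then ring C closed.
- Stereochemistry: the E alkene comes from the olefination. The only stereocentre, C2 (S), is set in the last step by chalcone isomerase.

Key step: step 6

Remarks: C2 is S in the SMILES given, which is the configuration chalcone isomerase delivers. β-Polycarbonyl compounds are drawn as keto tautomers although they should exist largely as enols. Chalcone isomerase is taken as a recombinant protein catalyst.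

Step 1
Reactants: 1 3,4-dihydroxybenzaldehyde; 2 1-bromo-3-methylbut-2-ene (prenyl bromide)
Product: 3 3-hydroxy-4-(3-methylbut-2-enyloxy)benzaldehyde
Conditions: 2 (1.05 equiv), NaHCO3, DMF, 40 °C
Reagents that add atoms: 1-bromo-3-methylbut-2-ene (compound 2), CC(C)=CCBr
Why: Williamson ether synthesis in which the 4-OH, para to the formyl group, is much more acidic than the 3-OH, so the weak base should generate only the 4-phenoxide and the allylic bromide should be taken up there.

Step 2
Reactants: 3 3-hydroxy-4-(3-methylbut-2-enyloxy)benzaldehyde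
Product: 4 4-(3-methylbut-2-enyloxy)-3-(triisopropylsilyloxy)benzaldehyde
Conditions: i-Pr3SiCl, imidazole, DMF, rt
Reagents that add atoms: triisopropylsilyl chloride, CC(C)[Si](Cl)(C(C)C)C(C)C
Why: Imidazole-promoted silylation of a phenol; the triisopropylsilyl ether is chosen because it should withstand amidine base, lithium amide and Mg(OMe)2 and can later be removed by fluoride under mildly acidic conditions that spare the prenyl ether.

Step 3
Reactants: 4 4-(3-methylbut-2-enyloxy)-3-(triisopropylsilyloxy)benzaldehyde; 5 diethyl [2-(methoxy(methyl)amino)-2-oxoethyl]phosphonate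
Product: 6 (2E)-N-methoxy-N-methyl-3-[4-(3-methylbut-2-enyloxy)-3-(triisopropylsilyloxy)phenyl]prop-2-enamide
Conditions: 5, LiCl, DBU, MeCN, rt
Reagents that add atoms: diethyl [2-(methoxy(methyl)amino)-2-oxoethyl]phosphonate (compound 5), CCOP(=O)(CC(=O)N(C)OC)OCC
Why: Horner–Wadsworth–Emmons olefination under Masamune–Roush conditions should give the E-configured cinnamoyl Weinreb amide directly, the mild amine base leaving the aryl silyl ether and the prenyl ether untouched.

Step 4
Reactants: 7 3-acetyl-4-hydroxy-6-methyl-2H-pyran-2-one (dehydroacetic acid)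
Product: 8 methyl 3,5-dioxohexanoate
Conditions: Mg(OMe)2, MeOH, reflux; then cold aq. HCl
Reagents that add atoms: Mg(OMe)2, CO[Mg]OC; methanol, CO
Why: Ring-opening methanolysis of the pyranone combined with retro-Claisen loss of the 3-acetyl group as methyl acetate, an established preparation of this diketo ester in which chelation by Mg2+ protects the product from further cleavage.

Step 5
Reactants: 8 methyl 3,5-dioxohexanoate; 6 (2E)-N-methoxy-N-methyl-3-[4-(3-methylbut-2-enyloxy)-3-(triisopropylsilyloxy)phenyl]prop-2-enamide
Product: 11 methyl (8E)-9-[4-(3-methylbut-2-enyloxy)-3-(triisopropylsilyloxy)phenyl]-3,5,7-trioxonon-8-enoate, via trilithium trianion 9 (not isolated), via tetrahedral adduct 10 (not isolated)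
Conditions: 8 (1.5 equiv), LiN(i-Pr)2 (3.2 equiv per 8), THF, 0 °C; then 6, −78 to 0 °C; then cold 1 M HCl
Reagents that add atoms: none
Why: Acylation of a β-polycarbonyl polyanion with a Weinreb amide, in which the ester of 8 is masked as its enolate, the terminal carbanion C6 of 9 (the last formed and most reactive site) should add 1,2 to the electron-rich cinnamoyl amide, and the chelated adduct 10 should collapse to the ketone only on acidic work-up, so neither over-addition nor proton transfer to the product intervenes.

Step 6
Reactants: 11 methyl (8E)-9-[4-(3-methylbut-2-enyloxy)-3-(triisopropylsilyloxy)phenyl]-3,5,7-trioxonon-8-enoate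
Product: 13 (2E)-3-[4-(3-methylbut-2-enyloxy)-3-(triisopropylsilyloxy)phenyl]-1-(2,4,6-trihydroxyphenyl)prop-2-en-1-one, via acylcyclohexanetrione 12 (not isolated)
Conditions: Mg(OMe)2 (5 equiv), MeOH, Ar, rt to 40 °C, dark; then cold 1 M HCl (pH 2–3)
Reagents that add atoms: none
Why: Mg(OMe)2 converts the 3,5,7-tricarbonyl array of 11 into an enolate chelated by Mg2+ in which the ketone carbons are masked and C6, flanked by C5 and C7, is the nucleophile; C6 adds to the only free electrophile, the C1 ester carbonyl, methoxide is expelled, and acylcyclohexanetrione 12 enolises irreversibly to the phloroglucinol ring A of 13. The closest known reaction type is the intramolecular Claisen (Dieckmann-type) condensation of 3,5,7-triketo esters to acylphloroglucinols, the laboratory counterpart of the chalcone synthase fold. Ring A closes in the 6-exo-trig mode, the enolate carbon attacking the exocyclic ester C=O and forming the bond that becomes C4a–C5 (equivalently C4a–C8a) of the flavanone. No stereocentre is created, and the E alkene is carried through unchanged. The step needs Claisen closure (C6 to C1) rather than aldol closure (C2 to C7) or lactonisation to a pyranone, and this should be secured by chelation of the tricarbonyl unit in anhydrous methanol, by the matched methyl ester and methoxide pair and by the poorly electrophilic, aryl-conjugated C7 carbonyl, while reversible conjugate additions to the enone drain into the irreversible aromatisation. In the basic medium the chalcone should stay open as its polyphenoxide (Mg2+ counter-ion), and the cold acidic quench carries it quickly through the near-neutral pH range in which ring C would close without control.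

Step 7
Reactants: 13 (2E)-3-[4-(3-methylbut-2-enyloxy)-3-(triisopropylsilyloxy)phenyl]-1-(2,4,6-trihydroxyphenyl)prop-2-en-1-one
Product: 14 (2E)-3-[3-hydroxy-4-(3-methylbut-2-enyloxy)phenyl]-1-(2,4,6-trihydroxyphenyl)prop-2-en-1-one
Conditions: KHF2 (2.5 equiv), MeOH, rt, dark
Reagents that add atoms: none
Why: Fluoride cleavage of an aryl silyl ether by bifluoride, whose mildly acidic medium should keep the 2',6'-dihydroxychalcone protonated and therefore open and should not ionise the prenyl ether.

Step 8
Reactants: 14 (2E)-3-[3-hydroxy-4-(3-methylbut-2-enyloxy)phenyl]-1-(2,4,6-trihydroxyphenyl)prop-2-en-1-one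
Product: 15 (2S)-5,7-dihydroxy-2-[3-hydroxy-4-(3-methylbut-2-enyloxy)phenyl]-2,3-dihydro-4H-chromen-4-one (Monotesone A)
Conditions: chalcone isomerase (recombinant, from Medicago sativa), KH2PO4/K2HPO4 buffer (50 mM, pH 6.5), DMSO (5% v/v), 20 °C, dark; then pH 4, EtOAc extraction
Reagents that add atoms: none
Why: Enzymatic intramolecular oxa-Michael addition, the chalcone isomerase ring closure of 2',4',6'-trihydroxychalcones, in which the active site should guide the 2'-phenoxide (the two ortho hydroxyls are equivalent) to the face of the β-carbon that gives the 2S centre, while a pH slightly below neutral and a high enzyme loading keep the uncatalysed racemic closure negligible.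

**Compound list**
1 | 3,4-dihydroxybenzaldehyde | O=Cc1ccc(O)c(O)c1 | starting material
2 | 1-bromo-3-methylbut-2-ene (prenyl bromide) | CC(C)=CCBr | starting material
3 | 3-hydroxy-4-(3-methylbut-2-enyloxy)benzaldehyde | CC(C)=CCOc1ccc(C=O)cc1O | intermediate
4 | 4-(3-methylbut-2-enyloxy)-3-(triisopropylsilyloxy)benzaldehyde | CC(C)=CCOc1ccc(C=O)cc1O[Si](C(C)C)(C(C)C)C(C)C | intermediate
5 | diethyl [2-(methoxy(methyl)amino)-2-oxoethyl]phosphonate | CCOP(=O)(CC(=O)N(C)OC)OCC | starting material
6 | (2E)-N-methoxy-N-methyl-3-[4-(3-methylbut-2-enyloxy)-3-(triisopropylsilyloxy)phenyl]prop-2-enamide | CON(C)C(=O)/C=C/c1ccc(OCC=C(C)C)c(O[Si](C(C)C)(C(C)C)C(C)C)c1 | intermediate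
7 | 3-acetyl-4-hydroxy-6-methyl-2H-pyran-2-one (dehydroacetic acid) | CC(=O)C1=C(O)C=C(C)OC1=O | starting material
8 | methyl 3,5-dioxohexanoate | COC(=O)CC(=O)CC(C)=O | intermediate
9 | trilithium trianion (tris-enolate) of methyl 3,5-dioxohexanoate | [Li+].[Li+].[Li+].C=C([O-])C=C([O-])C=C([O-])OC | intermediate (not isolated)
10 | tetrahedral adduct: trilithium salt of methyl (8E)-7-hydroxy-7-[methoxy(methyl)amino]-9-[4-(3-methylbut-2-enyloxy)-3-(triisopropylsilyloxy)phenyl]-3,5-dioxonon-8-enoate, racemic at C7 | [Li+].[Li+].[Li+].COC([O-])=CC([O-])=CC(=O)CC([O-])(N(C)OC)/C=C/c1ccc(OCC=C(C)C)c(O[Si](C(C)C)(C(C)C)C(C)C)c1 | intermediate (not isolated)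
11 | methyl (8E)-9-[4-(3-methylbut-2-enyloxy)-3-(triisopropylsilyloxy)phenyl]-3,5,7-trioxonon-8-enoate | COC(=O)CC(=O)CC(=O)CC(=O)/C=C/c1ccc(OCC=C(C)C)c(O[Si](C(C)C)(C(C)C)C(C)C)c1 | intermediate
12 | 2-{(2E)-3-[4-(3-methylbut-2-enyloxy)-3-(triisopropylsilyloxy)phenyl]prop-2-enoyl}cyclohexane-1,3,5-trione | O=C1CC(=O)C(C(=O)/C=C/c2ccc(OCC=C(C)C)c(O[Si](C(C)C)(C(C)C)C(C)C)c2)C(=O)C1 | intermediate (not isolated)
13 | (2E)-3-[4-(3-methylbut-2-enyloxy)-3-(triisopropylsilyloxy)phenyl]-1-(2,4,6-trihydroxyphenyl)prop-2-en-1-one | CC(C)=CCOc1ccc(/C=C/C(=O)c2c(O)cc(O)cc2O)cc1O[Si](C(C)C)(C(C)C)C(C)C | intermediate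
14 | (2E)-3-[3-hydroxy-4-(3-methylbut-2-enyloxy)phenyl]-1-(2,4,6-trihydroxyphenyl)prop-2-en-1-one | CC(C)=CCOc1ccc(/C=C/C(=O)c2c(O)cc(O)cc2O)cc1O | intermediate
15 | (2S)-5,7-dihydroxy-2-[3-hydroxy-4-(3-methylbut-2-enyloxy)phenyl]-2,3-dihydro-4H-chromen-4-one (Monotesone A) | CC(C)=CCOc1ccc([C@@H]2CC(=O)c3c(O)cc(O)cc3O2)cc1O | target

**Step count**
Total: 8 steps. Longest linear sequence: 7 steps (steps 1, 2, 3, 5, 6, 7, 8, from 3,4-dihydroxybenzaldehyde); step 4 supplies the second fragment for step 5.

**Steps most likely to fail**

Step 5. The polyanion may add in the conjugate sense to the cinnamoyl unit, or proton transfer may quench the terminal carbanion before acylation, and the polyketide chain may cyclise during work-up. The fallback sets out from 6 and returns at 11, moving the cinnamoyl C–C bond to a simpler dianion and using carbon dioxide, not an enone, as the electrophile for the trianion. Pentane-2,4-dione is deprotonated twice with LiN(i-Pr)2 in THF at 0 °C to the dilithium dianion of pentane-2,4-dione F1, which is acylated at its terminal carbon by 6 to give (1E)-1-[4-(3-methylbut-2-enyloxy)-3-(triisopropylsilyloxy)phenyl]oct-1-ene-3,5,7-trione F2. Treatment of F2 with LiN(i-Pr)2 (3 equiv) should give the trilithium trianion of this trione F3, which is carboxylated at the terminal methyl carbon with CO2 to (8E)-9-[4-(3-methylbut-2-enyloxy)-3-(triisopropylsilyloxy)phenyl]-3,5,7-trioxonon-8-enoic acid F4. Immediate esterification of F4 with Me3SiCHN2 in toluene/methanol at 0 °C leads back to 11.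

Step 8. Turnover of the non-natural 4-O-prenyl ring B pattern by the enzyme may be slow, so that uncatalysed closure competes and erodes the enantiomeric purity, or ring opening during isolation may cause partial racemisation. The fallback sets out from 14 and returns at 15 by resolution instead of asymmetric catalysis. Chalcone 14 is closed deliberately without control (NaOAc, EtOH, reflux) to racemic 5,7-dihydroxy-2-[3-hydroxy-4-(3-methylbut-2-enyloxy)phenyl]-2,3-dihydro-4H-chromen-4-one F5. The enantiomers of F5 are then separated by preparative HPLC on an amylose tris(3,5-dimethylphenylcarbamate) stationary phase to give 15. The 2R enantiomer can be racemised through the chalcone with mild base and resubmitted.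

Step 6. The chain may fold in the aldol sense (C2 onto C7), lactonise to a pyranone, or close ring C prematurely during work-up. Partial loss of the silyl ether would be harmless because step 7 removes it. The fallback sets out from 4 and returns at 13; ring A is then bought as an intact acylphloroglucinol and not built. Aldehyde 4 and commercial 1-(2,4,6-trihydroxyphenyl)ethanone are treated with excess LiN(SiMe3)2 in THF (−78 °C to rt). The fully deprotonated ketone should add to 4 to give 3-hydroxy-3-[4-(3-methylbut-2-enyloxy)-3-(triisopropylsilyloxy)phenyl]-1-(2,4,6-trihydroxyphenyl)propan-1-one F6 as its Li+ salt. F6 should lose water by E1cB elimination in the flask, and cold acidic work-up then delivers 13.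

**Further compounds**
F1 | step 5 | dilithium dianion of pentane-2,4-dione | [Li+].[Li+].C=C([O-])C=C(C)[O-]
F2 | step 5 | (1E)-1-[4-(3-methylbut-2-enyloxy)-3-(triisopropylsilyloxy)phenyl]oct-1-ene-3,5,7-trione | CC(=O)CC(=O)CC(=O)/C=C/c1ccc(OCC=C(C)C)c(O[Si](C(C)C)(C(C)C)C(C)C)c1
F3 | step 5 | trilithium trianion of (1E)-1-[4-(3-methylbut-2-enyloxy)-3-(triisopropylsilyloxy)phenyl]oct-1-ene-3,5,7-trione | [Li+].[Li+].[Li+].C=C([O-])C=C([O-])C=C([O-])/C=C/c1ccc(OCC=C(C)C)c(O[Si](C(C)C)(C(C)C)C(C)C)c1
F4 | step 5 | (8E)-9-[4-(3-methylbut-2-enyloxy)-3-(triisopropylsilyloxy)phenyl]-3,5,7-trioxonon-8-enoic acid | OC(=O)CC(=O)CC(=O)CC(=O)/C=C/c1ccc(OCC=C(C)C)c(O[Si](C(C)C)(C(C)C)C(C)C)c1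
F5 | step 8 | racemic 5,7-dihydroxy-2-[3-hydroxy-4-(3-methylbut-2-enyloxy)phenyl]-2,3-dihydro-4H-chromen-4-one | CC(C)=CCOc1ccc(C2CC(=O)c3c(O)cc(O)cc3O2)cc1O
F6 | step 6 | 3-hydroxy-3-[4-(3-methylbut-2-enyloxy)-3-(triisopropylsilyloxy)phenyl]-1-(2,4,6-trihydroxyphenyl)propan-1-one (racemic) | CC(C)=CCOc1ccc(C(O)CC(=O)c2c(O)cc(O)cc2O)cc1O[Si](C(C)C)(C(C)C)C(C)C
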